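**Retrosynthetic overview**

- Rivularin-c (9) comes from 5,5'-dibromo-3,3'-bioxindole (8): both C2–Br bonds are made from the lactam C=O groups with POBr3, which also aromatises pyrrole rings B and B'.
- Structural feature used: C2 and C2' are lone carbons, each lying between a ring nitrogen (N1, N1') and one end of the C3–C3' bond that joins rings B and B'. Both can therefore be brought in as CO across the C=C of a 2,2'-diaminostilbene whose alkene carbons become C3 and C3'.
- 8 comes from (E)-2,2'-diamino-5,5'-dibromostilbene (6) and two CO (7) in a single twofold oxidative aminocarbonylation that makes N1–C2, C2–C3, C3'–C2' and C2'–N1'; ring B closes first, ring B' second.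
- 6 comes from dinitrostilbene 5, made by Horner–Wadsworth–Emmons coupling of phosphonate 3 (from 5-bromo-2-nitrotoluene 1) with 5-bromo-2-nitrobenzaldehyde 4; benzene rings A and A' are bought with bromine already at C5 and C5'.

Key step: step 5

Remark: the target has no stereocentre and its C3–C3' axis is drawn without configuration, so no control of axial chirality is attempted; the two C3 stereocentres of 8 are transient and disappear in step 6.

**Route**

Step 1
Reactants: 1 5-bromo-2-nitrotoluene
Product: 2 5-bromo-2-nitrobenzyl bromide
Conditions: NBS (1.05 equiv), AIBN (5 mol %), PhCF3, 85 °C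
Reagents that add atoms: N-bromosuccinimide, O=C1CCC(=O)N1Br
Why: Wohl–Ziegler radical bromination; the methyl hydrogens are the only abstractable sp3 C–H bonds, and a small excess of NBS with an early stop should limit dibromination.

Step 2
Reactants: 2 5-bromo-2-nitrobenzyl bromide
Product: 3 diethyl (5-bromo-2-nitrobenzyl)phosphonate
Conditions: P(OEt)3 (1.3 equiv), toluene, 105 °C
Reagents that add atoms: triethyl phosphite, CCOP(OCC)OCC
Why: Michaelis–Arbuzov reaction; SN2 attack of phosphite on the benzylic bromide and dealkylation by bromide should proceed well below the temperature at which P(OEt)3 deoxygenates nitroarenes, and the aryl bromide is inert without a metal catalyst.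

Step 3
Reactants: 3 diethyl (5-bromo-2-nitrobenzyl)phosphonate; 4 5-bromo-2-nitrobenzaldehyde
Product: 5 (E)-5,5'-dibromo-2,2'-dinitrostilbene
Conditions: NaH, THF, 0 °C to rt; then water
Reagents that add atoms: none
Why: Horner–Wadsworth–Emmons olefination; the nitro-stabilised benzylic phosphonate carbanion adds reversibly to the non-enolisable, electron-poor aldehyde and should collapse to the (E)-stilbene.

Step 4
Reactants: 5 (E)-5,5'-dibromo-2,2'-dinitrostilbene
Product: 6 (E)-2,2'-diamino-5,5'-dibromostilbene
Conditions: Fe powder, AcOH/EtOH, 75 °C
Reagents that add atoms: none
Why: Béchamp-type iron/acid reduction works by stepwise electron transfer to the nitro groups and, unlike catalytic hydrogenation, should leave the stilbene C=C and both aryl bromides untouched.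

Step 5
Reactants: 6 (E)-2,2'-diamino-5,5'-dibromostilbene; 7 carbon monoxide (two equivalents incorporated)
Product: 8 (3S*,3'S*)-5,5'-dibromo-3,3'-bioxindole (like-configured racemate, one enantiomer drawn)
Conditions: PdI2 (5 mol %), KI (0.5 equiv), CO/air 4:1 (40 atm), MeCN (0.05 M), 80 °C
Reagents that add atoms: none
Why: Proposed new method: one aniline binds PdI2 and inserts CO to give a carbamoylpalladium iodide, which adds syn across the stilbene C=C so that the carbamoyl carbon bonds to the alkene carbon next to its own ring (future C3) and palladium lands on the other benzylic carbon (future C3'); that alkylpalladium, held in a five-membered chelate by the second ortho-NH2, inserts a second CO with retention and the acylpalladium is captured by the second nitrogen, after which zerovalent palladium and HI are returned to PdI2 by O2. The closest known reaction types are the oxidative bis-alkoxycarbonylation of styrenes and 1,2-disubstituted alkenes to succinates and the PdI2/KI oxidative carbonylation of 2-ethynylanilines to 3-(alkoxycarbonylmethylene)oxindoles; an alkene taking up two CO units that are both closed by amines has no counterpart. Ring B (N1, C2, C3, C3a, C7a) closes by 5-exo-trig carbamoylpalladation and ring B' by 5-exo-trig attack of N1' on the acylpalladium carbon (lactamisation). C3 and C3' are set relative to each other by the syn insertion on the E alkene followed by CO insertion with retention at C3', which should give the like-configured (3S*,3'S*) racemate; both centres are erased in step 6, so any epimerisation at the acidic C3–H is harmless. The step needs N-carbonylation and CO capture to outrun 5-endo aminopalladation (2-arylindole), 6-endo carbamoylpalladation (3-arylquinolin-2-one), beta-hydride elimination (3-benzylidene oxindole) and intermolecular urea formation, and what secures this is the high CO pressure, the iodide-rich and weakly alkene-philic catalyst, dilution, and the second ortho-amine, which sits where it can chelate the alkylpalladium and then trap the acylpalladium in a five-membered ring.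

Step 6
Reactants: 8 (3S*,3'S*)-5,5'-dibromo-3,3'-bioxindole
Product: 9 Rivularin-c (2,2',5,5'-tetrabromo-1H,1'H-3,3'-biindole)
Conditions: POBr3 (6 equiv), imidazole (2.5 equiv), ClCH2CH2Cl, 80 °C; then ice-water
Reagents that add atoms: phosphorus oxybromide (POBr3), O=P(Br)(Br)Br
Why: Known conversion of oxindoles into 2-bromoindoles; each lactam should react through its 2-hydroxyindole tautomer, with O-phosphorylation by POBr3 and bromide addition–elimination at C2 giving the aromatic 2-bromoindole, so that both C3 stereocentres become sp2 carbons.

**Compound list**

1 | 5-bromo-2-nitrotoluene | Cc1cc(Br)ccc1[N+](=O)[O-] | starting material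
2 | 5-bromo-2-nitrobenzyl bromide | BrCc1cc(Br)ccc1[N+](=O)[O-] | intermediate
3 | diethyl (5-bromo-2-nitrobenzyl)phosphonate | CCOP(=O)(Cc1cc(Br)ccc1[N+](=O)[O-])OCC | intermediate
4 | 5-bromo-2-nitrobenzaldehyde | O=Cc1cc(Br)ccc1[N+](=O)[O-] | starting material
5 | (E)-5,5'-dibromo-2,2'-dinitrostilbene | [O-][N+](=O)c1ccc(Br)cc1/C=C/c1cc(Br)ccc1[N+](=O)[O-] | intermediate
6 | (E)-2,2'-diamino-5,5'-dibromostilbene | Nc1ccc(Br)cc1/C=C/c1cc(Br)ccc1N | intermediate
7 | carbon monoxide | [C-]#[O+] | starting material
8 | (3S*,3'S*)-5,5'-dibromo-3,3'-bioxindole (5,5'-dibromo-1,1',3,3'-tetrahydro-2H,2'H-3,3'-biindole-2,2'-dione; racemate, one enantiomer drawn) | O=C1Nc2ccc(Br)cc2[C@@H]1[C@@H]1C(=O)Nc2ccc(Br)cc12 | intermediate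
9 | Rivularin-c (2,2',5,5'-tetrabromo-1H,1'H-3,3'-biindole) | Brc1ccc2[nH]c(Br)c(-c3c(Br)[nH]c4ccc(Br)cc34)c2c1 | target

**Step count**

Total steps: 6. Longest linear sequence: 6 steps (1 → 2 → 3 → 5 → 6 → 8 → 9); aldehyde 4 and carbon monoxide 7 are used as purchased.

**Steps most likely to fail**

1. Step 5 (Proposed new method). What may go wrong:
   - aminopalladation of the alkene ahead of N-carbonylation;
   - beta-hydride elimination before the second CO is taken up;
   - chain growth through urea links;
   - oxidative addition of zerovalent palladium into an aryl bromide;
   - dehydrogenation of the new C3–C3' bond by the iodine/air couple.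

   Fallback (known chemistry), setting out from dinitrostilbene 5 and rejoining the route at 8. The amine is kept out of the carbonylation altogether. Oxidative bis-methoxycarbonylation of 5, a known reaction type for styrenes and 1,2-disubstituted alkenes, should give by syn addition dimethyl (2S*,3S*)-2,3-bis(5-bromo-2-nitrophenyl)succinate F1. Conditions: Pd(OCOCF3)2, N,N'-bis(2,6-dimethylphenyl)butane-2,3-diimine, catalytic p-TsOH, p-benzoquinone, CO 4 bar, MeOH/THF, 20 °C. Fe powder in AcOH at 90 °C then reduces both nitro groups, and each o-aminoaryl acetate should lactamise in the same pot with loss of methanol, the classical reductive oxindole closure, to give 8.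

2. Step 6. What may go wrong: incomplete bromodeoxygenation of two hindered, poorly soluble lactams, and acid-promoted loss of bromine or oligomerisation of the electron-rich 2-bromoindole during the reaction or quench.

   Fallback, setting out from 8 and rejoining at 9. The bromines are introduced electrophilically instead of by lactam activation. Reduction of both lactams with i-Bu2AlH (CH2Cl2/THF, 0 °C to rt, mildly acidic work-up to dehydrate the hemiaminals) should give 5,5'-dibromo-1H,1'H-3,3'-biindole F2. NBS (2.0 equiv, THF, −78 to 0 °C) then brominates C2 and C2', the known 2-bromination of 3-substituted indoles through the 3-bromoindolenine, to give 9.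

3. Step 1. What may go wrong: sluggish hydrogen abstraction from the electron-poor methyl group together with over-bromination to the benzal dibromide, giving a mixture that is hard to separate.

   Fallback, setting out from aldehyde 4 and rejoining at 2. The radical C–H bromination is replaced by ionic chemistry. NaBH4 (MeOH, 0 °C) should reduce 4 to (5-bromo-2-nitrophenyl)methanol F3, and PBr3 (CH2Cl2, 0 °C) converts the benzylic alcohol into bromide 2.

**Further compounds**

F1 | step 5 | dimethyl (2S*,3S*)-2,3-bis(5-bromo-2-nitrophenyl)succinate (racemate, one enantiomer drawn) | COC(=O)[C@H](c1cc(Br)ccc1[N+](=O)[O-])[C@H](C(=O)OC)c1cc(Br)ccc1[N+](=O)[O-]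
F2 | step 6 | 5,5'-dibromo-1H,1'H-3,3'-biindole | Brc1ccc2[nH]cc(-c3c[nH]c4ccc(Br)cc34)c2c1
F3 | step 1 | (5-bromo-2-nitrophenyl)methanol | OCc1cc(Br)ccc1[N+](=O)[O-]
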